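The constants were set for the occasion; the result is computed.

If Sbt stays near its charge, the autocatalytic step is pseudo-first-order in Prd, with rate constant G = 0.0675 /s, while Prd exchanges with Sdp, forward 0.087 /s and back 0.0544 /s.

    Sbt → Prd (k1 = 2.3 × 10⁻⁴ /s)
    Prd ⇌ Sdp (K2 = 1.6, k2 = 0.087 /s)
    Sbt + Prd → 2 Prd (k3 = 0.27 /M/s)

| flask | Sbt | remark | time |
|---|---|---|---|
| ash | 0.25 M | one stirred flow tank at steady state, fed with the mixture as stated, mean residence time 30 s |  |
| larch | 0.25 M | a tube with plug flow, the mixed feed as stated, residence time 30 s | 30 s |
| elm | 0.25 M | everything together in a closed stirred flask, run for 30 s | 30 s |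
| cedar | 0.25 M | a single well-mixed tank run continuously and read at steady state, 150 s in it on average |  |

1. the set-up with the highest amount of Prd at the outlet or at the end, in percent of the Sbt put in ("none" if the first two lie within 2 percentage points) (ash / larch / elm / cedar / none)
2. amount of Prd at the outlet or at the end, in percent of the Sbt put in, ash
3. amount of Prd at the outlet or at the end, in percent of the Sbt put in, larch
4. amount of Prd at the outlet or at the end, in percent of the Sbt put in, elm
5. amount of Prd at the outlet or at the end, in percent of the Sbt put in, cedar

The reckoning here freezes Sbt at its charge, which makes the balances of Prd and Sdp linear. Their growing mode has rate λ = 0.0340 /s, the net growth rate of the Prd–Sdp pair at frozen Sbt, which is the larger eigenvalue of that two-species balance. It stays below G because Prd leaks into Sdp. Two times therefore matter: the growth time 1/λ = 29.4 s and the time spent in the vessel.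

Outflow subtracts 1/τ, with τ the mean residence time, from every mode, so at frozen Sbt a tank amplifies without bound where λτ exceeds one. In a closed flask, λt counts e-folds instead. Elm and larch follow the same equations, since a plug in the tube is a closed flask. Each has λt = 1.02, about one e-fold, while the direct step supplies a seed of about 0.690 % gradually over that time. Ash has the same ratio, 1.02, and so sits at the threshold. Cedar has λτ = 5.10, far past ash, and must spend Sbt until the ratio falls back. The order is cedar, then ash, then elm and larch together; this reckoning gives no tank yields.

The forecast, holding that “back-mixing wins”, named cedar, with 4.4 % for ash, 0.8 % for larch, 0.8 % for elm and 31.5 % for cedar.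

The simulation gives cedar first, with Prd at 4.38 % in ash, 0.814 % in larch, 0.814 % in elm and 31.5 % in cedar. In elm, Sbt at 30.0 s stands at 99 % of its charge. Carrying elm's Prd forward at λ from that moment to a reading at 2.0 min gives 17.4 %; that reading of elm shows Prd at 15.0 %, with Sbt down to 68 %.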